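The readings come from a simulation with made-up constants, noise included.

A chemist planning zeta, gamma and epsilon has cedar to go on, so read cedar first.

| setting | cedar | zeta | gamma | epsilon |
|---|---|---|---|---|
| starting complex | 8 mM | 8.0 mM | 12 mM | 20 mM |
| incoming ligand | 15 mM | 22.0 mM | 22.0 mM | 22.0 mM |
| remark | run made earlier |  |  |  |
| time |  | 25 min | 25 min | 25 min |

cedar run (percent of the starting complex charged)

| time / min | complex with two exchanged / % |
|---|---|
| 3.00 | 1.1 |
| 6.00 | 3.7 |
| 10.0 | 4.4 |
| 12.0 | 5.2 |
| 15.0 | 5.7 |

(each reading ± 0.3 percentage points)

- steps thought possible: starting complex + incoming ligand <-> leaving ligand + complex with one exchanged; complex with one exchanged + incoming ligand <-> leaving ligand + complex with two exchanged; 2 incoming ligand -> homo dimer; complex with one exchanged -> side product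
- "hardly changes" means that all values lie within two and a half points (for a concentration: within two and a half percent of the largest)
- no earlier run changes the charge of incoming ligand; that part of a forecast is a guess

- [complex with two exchanged] at the end for zeta, gamma, epsilon, in this order
- the shape of the row from first to last (falls, then rises / rises, then falls / falls all the way / rises all the way / hardly changes)

Cedar and zeta look nearly the same. Both hold 8.0 mM of starting complex, and they differ in incoming ligand, 15 mM against 22.0 mM. Cedar's complex with two exchanged gained 2.6 percentage points between 3.00 min and 6.00 min, but 0.5 points between 12.0 min and 15.0 min, a slower gain. Yet at its last reading that product held 0.912 mM of incoming ligand, far less than the charge, so its own demand does not account for the slowing.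

I read the slowing as the homo dimer step taking incoming ligand away, a loss that needs no complex. If so, c(complex with two exchanged) follows the ligand charge, not the complex charge.

So I carry the ligand yield, a yield on the charge: c(complex with two exchanged) made per c(incoming ligand) charged, 3.04 %. It comes from one reading with a scatter of 0.3 points. Zeta should then end at 0.669 mM, which is 8.36 % of its charge. Gamma and epsilon hold the same 22.0 mM, so my row stays near that value and hardly changes. No earlier run varies the ligand charge, so this is a guess.

The forecast differs from my reckoning: it gave 0.9 mM, 1.15 mM and 1.5 mM, rises all the way, with the words “Yield falls, but absolute product still rises”.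

The flask gives 0.559 mM, 0.611 mM and 0.587 mM, so the row rises, then falls.

    starting complex + incoming ligand ⇌ leaving ligand + complex with one exchanged (K = 14.0, k = 3.70 L mol⁻¹ min⁻¹)
    complex with one exchanged + incoming ligand ⇌ leaving ligand + complex with two exchanged (K = 0.580, k = 8.50 L mol⁻¹ min⁻¹)
    2 incoming ligand → homo dimer (k = 8.20 L mol⁻¹ min⁻¹)
    complex with one exchanged → side product (k = 0.0290 min⁻¹)

In zeta at 25.0 min, homo dimer stands at 8.47 mM, which holds 77.0 % of the incoming ligand charged, and 7.33 % of that charge is left. Zeta's ligand yield comes out at 2.54 %, lower than cedar's, so my value was too high. Epsilon holds 2.50 times zeta's starting complex, and its ligand yield is 2.67 %.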